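**Retrosynthetic overview**
- The target is (2S)-5,7-dihydroxy-4'-methoxy-8-prenylflavanone. Rings A and B are bought as arenes, ring C is the only ring built, and C2 is the only stereocentre.
- Feature used: in ring C, bonds O1–C2 and C3–C4 enclose the unit C2–C3 that carries ring B, which is 4-vinylanisole. C4, C4a, C8a and O1 are the formyl carbon, two ring A carbons and the phenol oxygen of a salicylaldehyde.
- Late disconnections: the phenols come from aryl TBS ethers, and C4=O comes from C4–OH and that from C4–OMe. C4 leaves the cycloaddition at the carbinol level, so one oxidation is still needed.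
- Key disconnection: retro hetero-Diels–Alder of ring C into a C4-methoxy ortho-quinone methide (salicylaldehyde plus trimethyl orthoformate) and 4-vinylanisole, under a confined chiral Brønsted acid.
- The salicylaldehyde comes from 2,4,6-trihydroxybenzaldehyde by C-prenylation and a bis-silylation that leaves free only the hydroxyl beside the prenyl group. This fixes the 8-prenyl constitution.

Key step: step 3

Assumption: no model predicts the sense of induction of the confined acid for this substrate, so whichever catalyst antipode delivers the 2S series is used, as judged from a first run.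

**Step 1**
Reactants: 1 2,4,6-trihydroxybenzaldehyde; 2 prenyl bromide (1-bromo-3-methylbut-2-ene)
Product: 3 2,4,6-trihydroxy-3-(3-methylbut-2-enyl)benzaldehyde
Conditions: KOH (1.0 equiv), H2O, 0 °C to rt, 2 (0.9 equiv) added slowly; acidify to pH 4, chromatography
Reagents that add atoms: none
Why: This is C-allylation of an ambident phloroglucinol-type phenoxide, in which hydrogen bonding by water shields the oxygens so that the ring carbon attacks the soft allylic bromide, the two open ring positions are equivalent so only one mono-prenyl isomer can form, and a deficit of 2 curbs double alkylation.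

**Step 2**
Reactants: 3 2,4,6-trihydroxy-3-(3-methylbut-2-enyl)benzaldehyde
Product: 4 4,6-bis(tert-butyldimethylsilyloxy)-2-hydroxy-3-(3-methylbut-2-enyl)benzaldehyde
Conditions: TBSCl (2.1 equiv), imidazole (4.5 equiv), CH2Cl2–DMF, 0 °C
Reagents that add atoms: tert-butyldimethylsilyl chloride (TBSCl), CC(C)(C)[Si](C)(C)Cl
Why: This is phenol silylation under steric control, in which the non-chelated para hydroxyl reacts first and, of the two chelating ortho hydroxyls, the one next to the ring hydrogen is silylated faster than the one wedged between formyl and prenyl, which stays free when only two equivalents of the bulky chloride are offered.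

**Step 3**
Reactants: 4 4,6-bis(tert-butyldimethylsilyloxy)-2-hydroxy-3-(3-methylbut-2-enyl)benzaldehyde; 5 4-vinylanisole (3 equiv)
Product: 8 (2S,4S)-5,7-bis(tert-butyldimethylsilyloxy)-4-methoxy-2-(4-methoxyphenyl)-8-(3-methylbut-2-enyl)chroman (2,4-cis), via dimethyl acetal 6 (not isolated), via methoxy ortho-quinone methide 7 (not isolated)
Conditions: HC(OMe)3 (1.5 equiv), imidodiphosphoric acid built from two 3,3'-bis(2,4,6-triethylphenyl)-BINOL units (5 mol %, enantiomer giving 2S,4S), 5 Å MS, toluene, 0 °C; chromatography on Et3N-deactivated silica
Reagents that add atoms: trimethyl orthoformate, COC(OC)OC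
Why: Proposed new method: the chiral acid first catalyses acetal exchange of 4 with the orthoformate to 6, which loses methanol to give the C4-methoxy ortho-quinone methide 7, present as its O-protonated oxocarbenium form in a contact ion pair with the confined imidodiphosphate anion and stabilised by the two silyloxy donors of ring A. The unsubstituted alkene carbon of 5 bonds to C4 and the C8a oxygen closes on the anisyl-stabilised benzylic carbon, so that ring C is closed as a six-membered pyran in an inverse-electron-demand, strongly asynchronous hetero-Diels–Alder [4+2] mode (O1, C8a, C4a, C4 from 7; C3, C2 from 5). The closest known reaction types are the racemic acid-catalysed three-component union of salicylaldehydes, orthoformates and styrenes to 4-alkoxy-2-arylchromans and the imidodiphosphate-catalysed enantioselective intramolecular cycloadditions of salicylaldehyde-derived ortho-quinone methides, and only the enantioselective intermolecular form is without precedent. C4 is set by the face of 7 that the chiral anion leaves open, and C2 is set relative to C4 by endo approach of the aryl group to (E)-7 (in the stepwise limit a chair-like closure with both substituents pseudo-equatorial), which gives the 2,4-cis isomer. Because a trans isomer formed on the same methide face would carry the opposite configuration at C2, it is removed here by chromatography and is not pooled, since C4 is erased later and C2 alone decides the enantiomeric purity of the target. Regiochemistry (aryl on C2) follows from the matched polarity of the partners, the 8-prenyl constitution from the fact that only the hydroxyl beside the prenyl group is free, and chemoselectivity from the much higher nucleophilicity of 5 compared with the trisubstituted prenyl olefin together with an acid too weak to protonate that olefin or to cleave aryl silyl ethers.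

**Step 4**
Reactants: 8 (2S,4S)-5,7-bis(tert-butyldimethylsilyloxy)-4-methoxy-2-(4-methoxyphenyl)-8-(3-methylbut-2-enyl)chroman
Product: 9 (2S)-5,7-bis(tert-butyldimethylsilyloxy)-2-(4-methoxyphenyl)-8-(3-methylbut-2-enyl)chroman-4-ol (mixture of C4 epimers)
Conditions: camphorsulfonic acid (5 mol %), THF–H2O 4:1, 0 °C to rt; pH 7 buffer; used without silica-gel purification
Reagents that add atoms: water, O
Why: This is acid-catalysed SN1 solvolysis of a benzylic ether, in which the C4 cation is stabilised by O1 and by the 5- and 7-silyloxy groups and therefore forms under acid too weak to open O1–C2, protonate the prenyl olefin or cleave aryl silyl ethers, the excess of water drives the exchange, and scrambling of C4 is harmless because C2 is untouched and C4 becomes sp2 in the next step.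

**Step 5**
Reactants: 9 (2S)-5,7-bis(tert-butyldimethylsilyloxy)-2-(4-methoxyphenyl)-8-(3-methylbut-2-enyl)chroman-4-ol
Product: 10 (2S)-5,7-bis(tert-butyldimethylsilyloxy)-2-(4-methoxyphenyl)-8-(3-methylbut-2-enyl)chroman-4-one
Conditions: nPr4N[RuO4] (5 mol %), N-methylmorpholine N-oxide (NMO, 1.5 equiv), 4 Å MS, CH2Cl2, 0 °C to rt
Reagents that add atoms: none
Why: The Ley–Griffith oxidation converts both C4 epimers of the acid-sensitive benzylic alcohol into one ketone under neutral conditions that spare the prenyl olefin and the silyl ethers and are not basic enough to start retro-oxa-Michael opening at C2.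

**Step 6**
Reactants: 10 (2S)-5,7-bis(tert-butyldimethylsilyloxy)-2-(4-methoxyphenyl)-8-(3-methylbut-2-enyl)chroman-4-one
Product: 11 (2S)-5,7-dihydroxy-2-(4-methoxyphenyl)-8-(3-methylbut-2-enyl)-2,3-dihydrochromen-4-one (target)
Conditions: Et3N·3HF (4 equiv), THF, 0 °C to rt; work-up at pH 5–6
Reagents that add atoms: none
Why: Fluoride-mediated cleavage of the aryl silyl ethers in a slightly acidic medium avoids free phenoxide and enolate, so that ring opening to the chalcone (the racemisation path of flavanones) does not start, and the medium is far too weakly acidic to cyclise the 7-hydroxyl onto the prenyl olefin.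

**Compound list**
1 | 2,4,6-trihydroxybenzaldehyde | O=Cc1c(O)cc(O)cc1O | starting material
2 | prenyl bromide | CC(C)=CCBr | starting material
3 | 2,4,6-trihydroxy-3-(3-methylbut-2-enyl)benzaldehyde | O=Cc1c(O)cc(O)c(CC=C(C)C)c1O | intermediate
4 | 4,6-bis(tert-butyldimethylsilyloxy)-2-hydroxy-3-(3-methylbut-2-enyl)benzaldehyde | O=Cc1c(O)c(CC=C(C)C)c(O[Si](C)(C)C(C)(C)C)cc1O[Si](C)(C)C(C)(C)C | intermediate
5 | 4-vinylanisole | C=Cc1ccc(OC)cc1 | starting material
6 | dimethyl acetal of 4 (not isolated) | COC(OC)c1c(O)c(CC=C(C)C)c(O[Si](C)(C)C(C)(C)C)cc1O[Si](C)(C)C(C)(C)C | intermediate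
7 | (E)-6-(methoxymethylidene)-3,5-bis(tert-butyldimethylsilyloxy)-2-(3-methylbut-2-enyl)cyclohexa-2,4-dien-1-one, the methoxy ortho-quinone methide (not isolated) | CO/C=C1/C(=O)C(CC=C(C)C)=C(O[Si](C)(C)C(C)(C)C)C=C1O[Si](C)(C)C(C)(C)C | intermediate
8 | (2S,4S)-5,7-bis(tert-butyldimethylsilyloxy)-4-methoxy-2-(4-methoxyphenyl)-8-(3-methylbut-2-enyl)chroman | COc1ccc([C@@H]2C[C@H](OC)c3c(O[Si](C)(C)C(C)(C)C)cc(O[Si](C)(C)C(C)(C)C)c(CC=C(C)C)c3O2)cc1 | intermediate
9 | (2S)-5,7-bis(tert-butyldimethylsilyloxy)-2-(4-methoxyphenyl)-8-(3-methylbut-2-enyl)chroman-4-ol, C4 epimers | COc1ccc([C@@H]2CC(O)c3c(O[Si](C)(C)C(C)(C)C)cc(O[Si](C)(C)C(C)(C)C)c(CC=C(C)C)c3O2)cc1 | intermediate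
10 | (2S)-5,7-bis(tert-butyldimethylsilyloxy)-2-(4-methoxyphenyl)-8-(3-methylbut-2-enyl)chroman-4-one | COc1ccc([C@@H]2CC(=O)c3c(O[Si](C)(C)C(C)(C)C)cc(O[Si](C)(C)C(C)(C)C)c(CC=C(C)C)c3O2)cc1 | intermediate
11 | (2S)-5,7-dihydroxy-2-(4-methoxyphenyl)-8-(3-methylbut-2-enyl)-2,3-dihydrochromen-4-one | COc1ccc([C@@H]2CC(=O)c3c(O)cc(O)c(CC=C(C)C)c3O2)cc1 | target

Total step count: 6. Longest linear sequence: 6 (1 to 11).

**Steps most likely to fail**

*Step 3.*
- Turnover may be slow, because the methide is strongly stabilised and crowded by the peri silyloxy group while the acid is weak. That leaves time for cationic oligomerisation of the styrene.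
- Closure through a free anisyl cation, or a shift of the methide geometry caused by the peri group, may erode facial and cis/trans selectivity and with it the purity at C2.
- The fallback uses known chemistry, sets out from 4 and 5, and comes back at 10.
- The same three components are joined with Sc(OTf)3 (5 mol %) in CH2Cl2 at 0 °C to the racemic 4-methoxychroman F1. All diastereomers are pooled, since no configuration at C2 is at stake.
- Solvolysis and Ley–Griffith oxidation as in steps 4 and 5 then give the racemic chroman-4-ol F2 and the racemic silylated flavanone F3.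
- F3 is resolved kinetically by Noyori asymmetric transfer hydrogenation with RuCl(p-cymene)[(R,R)-TsDPEN], HCO2H–Et3N 5:2, EtOAc, rt, stopped near half conversion.
- This catalyst forms 4R carbinols and reaches C4 readily only from the face opposite the 2-aryl group. The 2R ketone should therefore be reduced to the (2R,4R)-cis-chroman-4-ol F4, while the 2S ketone 10 remains and is separated by chromatography.

*Step 4.*
- The C4 cation may lose H3 to give the flav-3-ene, or alkylate C6 of a second molecule. Long exposure to acid may also start loss of a silyl group.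
- The fallback sets out from 8 and comes back at 10 in one operation: DDQ (1.2 equiv), CH2Cl2–pH 7 buffer 10:1, 0 °C.
- Hydride is abstracted from C4–H, water adds to the methoxy-stabilised cation, and the hemiketal collapses to the ketone.
- This is the known oxidative cleavage of electron-rich benzylic ethers, and C4 is the known site of DDQ attack in 5,7-dioxygenated flavans.
- It is not the first choice because the benzylic and allylic CH2 of the prenyl group competes as a hydride donor, so the oxidant has to be dosed.
- This path makes no compound outside the list (F0).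

*Step 2.*
- Discrimination between the two chelating hydroxyls may be incomplete. The regioisomeric bis-ether would carry the 6-prenyl series through the route.
- The fallback sets out from 1 and comes back at 4, without passing through 3.
- Compound 1, whose two ortho hydroxyls are equivalent, is silylated first (TBSCl, 2.1 equiv, imidazole, CH2Cl2–DMF, 0 °C) to 2,4-bis(tert-butyldimethylsilyloxy)-6-hydroxybenzaldehyde F5.
- N-Iodosuccinimide in CH2Cl2 at 0 °C should iodinate the position between the free hydroxyl and one silyloxy group, because the other open position is shielded by two silyloxy groups. This gives 4,6-bis(tert-butyldimethylsilyloxy)-2-hydroxy-3-iodobenzaldehyde F6.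
- Stille coupling of F6 with tributyl(3-methylbut-2-enyl)stannane, Pd(PPh3)4, DMF, 80 °C, places the linear prenyl group on that carbon and gives 4.

**Further compounds**
F1 | step 3 | (±)-5,7-bis(tert-butyldimethylsilyloxy)-4-methoxy-2-(4-methoxyphenyl)-8-(3-methylbut-2-enyl)chroman, racemic, both diastereomers | COc1ccc(C2CC(OC)c3c(O[Si](C)(C)C(C)(C)C)cc(O[Si](C)(C)C(C)(C)C)c(CC=C(C)C)c3O2)cc1
F2 | step 3 | (±)-5,7-bis(tert-butyldimethylsilyloxy)-2-(4-methoxyphenyl)-8-(3-methylbut-2-enyl)chroman-4-ol, racemic, both diastereomers | COc1ccc(C2CC(O)c3c(O[Si](C)(C)C(C)(C)C)cc(O[Si](C)(C)C(C)(C)C)c(CC=C(C)C)c3O2)cc1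
F3 | step 3 | (±)-5,7-bis(tert-butyldimethylsilyloxy)-2-(4-methoxyphenyl)-8-(3-methylbut-2-enyl)chroman-4-one, racemic | COc1ccc(C2CC(=O)c3c(O[Si](C)(C)C(C)(C)C)cc(O[Si](C)(C)C(C)(C)C)c(CC=C(C)C)c3O2)cc1
F4 | step 3 | (2R,4R)-5,7-bis(tert-butyldimethylsilyloxy)-2-(4-methoxyphenyl)-8-(3-methylbut-2-enyl)chroman-4-ol (2,4-cis) | COc1ccc([C@H]2C[C@@H](O)c3c(O[Si](C)(C)C(C)(C)C)cc(O[Si](C)(C)C(C)(C)C)c(CC=C(C)C)c3O2)cc1
F0 | step 4 | none | none
F5 | step 2 | 2,4-bis(tert-butyldimethylsilyloxy)-6-hydroxybenzaldehyde | O=Cc1c(O)cc(O[Si](C)(C)C(C)(C)C)cc1O[Si](C)(C)C(C)(C)C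
F6 | step 2 | 4,6-bis(tert-butyldimethylsilyloxy)-2-hydroxy-3-iodobenzaldehyde | O=Cc1c(O)c(I)c(O[Si](C)(C)C(C)(C)C)cc1O[Si](C)(C)C(C)(C)C
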